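Cuts, in retrosynthetic order: the five O‑benzyl bonds; the flavonol C3–OH bond, the pyranone O1–C2 bond and the chalcone Cα=Cβ bond (back to a dihydrobenzofuran‑5‑carbaldehyde and dibenzylated phloroacetophenone); the aryl–CHO bond (from an aryl bromide); the O1–C2 bond of the dihydrofuran; the C2–C3 bond (aldol of an arylacetyl imide with O‑allylvanillin).
Enabling feature: C2 of the dihydrofuran ring (O1–C2–C3) is benzylic, bonded to ring oxygen O1 and para to the phenolic OH of the guaiacyl ring, so a C2 carbinol can lose water to a flat para‑quinone methide that the ortho phenol oxygen of the bromocatechol ring recaptures as the O1–C2 bond.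
Forward order: arylacetic acid from 2,3‑dihydroxybenzaldehyde; chain joined by the aldol; dihydrofuran ring closed through the quinone methide; bromide turned into the aldehyde; chalcone; pyranone ring closed oxidatively, then C3 hydroxylation and global debenzylation.
Stereochemistry: C3 (S) comes from the enolate face fixed by (R)‑4‑benzyl‑2‑oxazolidinone; C2 (R) is set trans to the CH2OH group of C3 in the ring closure (substrate and thermodynamic control); the aldol carbinol centre is erased on purpose.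

Key step: step 11

Remark: the target is read from its SMILES as the (2R,3S) trans isomer, with dihydrobenzofuran numbering O1, C2 (guaiacyl), C3 (CH2OH), C5 (flavonol), C7 (OH).

Step 1
Reactants: 1 2,3-dihydroxybenzaldehyde
Product: 2 3-(benzyloxy)-2-hydroxybenzaldehyde
Conditions: NaH (2.2 equiv), DMSO, rt; BnBr (1.0 equiv), rt; aq. HCl work-up
Reagents that add atoms: benzyl bromide, BrCc1ccccc1
Why: In the dianion the 3‑phenoxide is the more nucleophilic oxygen, because the 2‑phenoxide is delocalised into and chelated by the ortho formyl group, so one equivalent of benzyl bromide should give the 3‑O‑benzyl ether (regioselective Williamson etherification).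

Step 2
Reactants: 2 3-(benzyloxy)-2-hydroxybenzaldehyde
Product: 3 3-(benzyloxy)-5-bromo-2-hydroxybenzaldehyde
Conditions: Br2 (1.05 equiv), NaOAc, AcOH, rt
Reagents that add atoms: bromine, BrBr
Why: Electrophilic aromatic bromination goes para to the free phenol (both ortho positions are occupied), the same pattern as the bromination of o‑vanillin.

Step 3
Reactants: 3 3-(benzyloxy)-5-bromo-2-hydroxybenzaldehyde
Product: 4 2-(allyloxy)-3-(benzyloxy)-5-bromobenzaldehyde
Conditions: allyl bromide, K2CO3, DMF, 50 °C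
Reagents that add atoms: allyl bromide, C=CCBr
Why: Williamson allylation of the remaining phenol installs a group that tolerates the basic steps ahead and can later be removed under neutral conditions beside the benzyl ether and the aryl bromide.

Step 4
Reactants: 4 2-(allyloxy)-3-(benzyloxy)-5-bromobenzaldehyde
Product: 6 2-[2-(allyloxy)-3-(benzyloxy)-5-bromophenyl]acetonitrile, via N-formyl vinyl sulfone 5 (not isolated)
Conditions: TosMIC (1.2 equiv), t-BuOK (2.4 equiv), DME, −40 °C; then MeOH, reflux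
Reagents that add atoms: p-toluenesulfonylmethyl isocyanide (TosMIC), Cc1ccc(cc1)S(=O)(=O)C[N+]#[C-]
Why: Van Leusen reductive cyanation: metalated TosMIC adds to the aldehyde, the oxazoline opens to the N‑formyl vinyl sulfone, and methanolysis (loss of methyl formate and sulfinate) should leave the one‑carbon‑homologated nitrile.

Step 5
Reactants: 6 2-[2-(allyloxy)-3-(benzyloxy)-5-bromophenyl]acetonitrile
Product: 7 2-[2-(allyloxy)-3-(benzyloxy)-5-bromophenyl]acetic acid
Conditions: KOH, EtOH/H2O, reflux; then aq. HCl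
Reagents that add atoms: water, O; potassium hydroxide, [K+].[OH-]
Why: Alkaline nitrile hydrolysis, to which the aryl allyl ether, the benzyl ether and the aryl bromide are inert.

Step 6
Reactants: 7 2-[2-(allyloxy)-3-(benzyloxy)-5-bromophenyl]acetic acid; 8 (R)-4-benzyl-2-oxazolidinone
Product: 10 (R)-3-{2-[2-(allyloxy)-3-(benzyloxy)-5-bromophenyl]acetyl}-4-benzyloxazolidin-2-one, via mixed pivalic anhydride 9 (not isolated)
Conditions: PivCl, Et3N, THF, −20 °C; then 8, LiCl, −20 °C → rt
Reagents that add atoms: none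
Why: N‑Acylation of the oxazolidinone through the mixed pivalic anhydride under LiCl/Et3N activation, which avoids an organolithium base in the presence of the aryl bromide.

Step 7
Reactants: 11 vanillin
Product: 12 4-(allyloxy)-3-methoxybenzaldehyde
Conditions: allyl bromide, K2CO3, acetone, reflux
Reagents that add atoms: allyl bromide, C=CCBr
Why: Williamson etherification of the phenol gives the aldehyde partner with the same neutral‑removable group as in 10.

Step 8
Reactants: 10 (R)-3-{2-[2-(allyloxy)-3-(benzyloxy)-5-bromophenyl]acetyl}-4-benzyloxazolidin-2-one; 12 4-(allyloxy)-3-methoxybenzaldehyde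
Product: 15 (R)-3-[(2R,3R)-2-[2-(allyloxy)-3-(benzyloxy)-5-bromophenyl]-3-[4-(allyloxy)-3-methoxyphenyl]-3-hydroxypropanoyl]-4-benzyloxazolidin-2-one, via Z-dibutylboron enolate 13 (not isolated), via dibutylboron aldolate 14 (not isolated)
Conditions: Bu2BOTf, iPr2NEt, CH2Cl2, −78 → 0 °C; 12, −78 → 0 °C; pH 7 buffer, MeOH, 30% H2O2, 0 °C
Reagents that add atoms: none
Why: Evans syn aldol: the Z‑boron enolate should react through a Zimmerman–Traxler chair on the face away from the auxiliary's benzyl group, which fixes the α‑aryl carbon as R (the future C3), while the 3R carbinol formed with it is erased in step 11.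

Step 9
Reactants: 15 (R)-3-[(2R,3R)-2-[2-(allyloxy)-3-(benzyloxy)-5-bromophenyl]-3-[4-(allyloxy)-3-methoxyphenyl]-3-hydroxypropanoyl]-4-benzyloxazolidin-2-one
Product: 16 (1R,2S)-2-[2-(allyloxy)-3-(benzyloxy)-5-bromophenyl]-1-[4-(allyloxy)-3-methoxyphenyl]propane-1,3-diol
Conditions: LiBH4, H2O (1 equiv), THF, 0 °C
Reagents that add atoms: none
Why: Reductive cleavage of the N‑acyl oxazolidinone with LiBH4 should give the primary alcohol and release the auxiliary without touching the α‑aryl centre, whose descriptor changes from R to S only because the CIP priorities change.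

Step 10
Reactants: 16 (1R,2S)-2-[2-(allyloxy)-3-(benzyloxy)-5-bromophenyl]-1-[4-(allyloxy)-3-methoxyphenyl]propane-1,3-diol
Product: 17 (1R,2S)-2-[3-(benzyloxy)-5-bromo-2-hydroxyphenyl]-1-(4-hydroxy-3-methoxyphenyl)propane-1,3-diol
Conditions: Pd(PPh3)4 (5 mol %), morpholine, THF, rt
Reagents that add atoms: none
Why: Tsuji–Trost deallylation: Pd(0) ionises both aryl allyl ethers at room temperature and morpholine takes up the π‑allyl units, while oxidative addition into the electron‑rich aryl bromide is slow under these conditions and the non‑acidic medium leaves the 4‑hydroxybenzylic carbinol un‑ionised.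

Step 11
Reactants: 17 (1R,2S)-2-[3-(benzyloxy)-5-bromo-2-hydroxyphenyl]-1-(4-hydroxy-3-methoxyphenyl)propane-1,3-diol
Product: 19 [(2R,3S)-7-(benzyloxy)-5-bromo-2-(4-hydroxy-3-methoxyphenyl)-2,3-dihydro-1-benzofuran-3-yl]methanol, via para-quinone methide 18 (not isolated)
Conditions: p-TsOH·H2O (0.2 equiv), MeCN (0.02 M), 0 °C → rt
Reagents that add atoms: none
Why: Protonation of the benzylic hydroxyl and loss of water, pushed by the para phenolic OH of the guaiacyl ring, should give the planar para‑quinone methide 18, so the C1 configuration inherited from the aldol is erased and either carbinol epimer would serve. The closest known reaction type is the acid‑catalysed closure of 2‑(2‑hydroxyaryl)‑1‑(4‑hydroxyaryl)propane‑1,3‑diols to trans‑phenylcoumarans, an intramolecular oxa‑1,6‑addition to a quinone methide. The dihydrofuran ring closes 5‑exo‑trig: the phenol oxygen ortho to the side chain attacks the exocyclic methide carbon and forms O1–C2 while the guaiacyl ring re‑aromatises. The new centre C2 is controlled by C3, since attack is expected on the methide face anti to the CH2OH group, and because the product is itself a para‑hydroxybenzylic aryl ether that can re‑ionise under the same acid, any cis isomer should equilibrate to the more stable trans (2R,3S) ring. The step needs chemoselectivity for the ortho phenol over the primary alcohol and over intermolecular capture; ring size secures the first (the primary hydroxyl could only close an oxetane and the 3‑oxygen is benzylated and out of reach) and high dilution in a non‑nucleophilic solvent the second. C3 carries no acidic or ionisable group and should pass through unchanged.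

Step 12
Reactants: 19 [(2R,3S)-7-(benzyloxy)-5-bromo-2-(4-hydroxy-3-methoxyphenyl)-2,3-dihydro-1-benzofuran-3-yl]methanol
Product: 20 (2R,3S)-7-(benzyloxy)-3-[(benzyloxy)methyl]-2-[4-(benzyloxy)-3-methoxyphenyl]-5-bromo-2,3-dihydro-1-benzofuran
Conditions: BnBr (2.4 equiv), then NaH (2.5 equiv), n-Bu4NI (cat.), DMF, 0 °C → rt
Reagents that add atoms: benzyl bromide, BrCc1ccccc1
Why: Williamson benzylation of the phenoxide and the primary alkoxide in one operation; capping the guaiacyl phenol also shuts off re‑opening of the ring through the quinone methide in all later steps.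

Step 13
Reactants: 20 (2R,3S)-7-(benzyloxy)-3-[(benzyloxy)methyl]-2-[4-(benzyloxy)-3-methoxyphenyl]-5-bromo-2,3-dihydro-1-benzofuran
Product: 22 (2R,3S)-7-(benzyloxy)-3-[(benzyloxy)methyl]-2-[4-(benzyloxy)-3-methoxyphenyl]-2,3-dihydro-1-benzofuran-5-carbaldehyde, via aryllithium 21 (not isolated)
Conditions: n-BuLi (1.1 equiv), THF, −78 °C; DMF, −78 → 0 °C; aq. NH4Cl
Reagents that add atoms: N,N-dimethylformamide, CN(C)C=O
Why: Bromine–lithium exchange at −78 °C is faster than any deprotonation of the benzylic ethers, and formylation of the aryllithium with DMF (Bouveault) should give the aldehyde.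

Step 14
Reactants: 23 2,4,6-trihydroxyacetophenone
Product: 24 1-[2,4-bis(benzyloxy)-6-hydroxyphenyl]ethan-1-one
Conditions: BnBr (2.05 equiv), K2CO3, DMF, rt
Reagents that add atoms: benzyl bromide, BrCc1ccccc1
Why: Williamson benzylation takes the 4‑hydroxyl and one ortho hydroxyl, while the other ortho hydroxyl stays free because it is hydrogen‑bonded to the ketone.

Step 15
Reactants: 22 (2R,3S)-7-(benzyloxy)-3-[(benzyloxy)methyl]-2-[4-(benzyloxy)-3-methoxyphenyl]-2,3-dihydro-1-benzofuran-5-carbaldehyde; 24 1-[2,4-bis(benzyloxy)-6-hydroxyphenyl]ethan-1-one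
Product: 25 (E)-1-[2,4-bis(benzyloxy)-6-hydroxyphenyl]-3-{(2R,3S)-7-(benzyloxy)-3-[(benzyloxy)methyl]-2-[4-(benzyloxy)-3-methoxyphenyl]-2,3-dihydro-1-benzofuran-5-yl}prop-2-en-1-one
Conditions: KOH (50% aq.), EtOH/THF, rt; then aq. HCl
Reagents that add atoms: none
Why: Claisen–Schmidt condensation of the methyl ketone with the non‑enolisable aldehyde should give the E‑chalcone, and neither ring stereocentre is acidic under hydroxide.

Step 16
Reactants: 25 (E)-1-[2,4-bis(benzyloxy)-6-hydroxyphenyl]-3-{(2R,3S)-7-(benzyloxy)-3-[(benzyloxy)methyl]-2-[4-(benzyloxy)-3-methoxyphenyl]-2,3-dihydro-1-benzofuran-5-yl}prop-2-en-1-one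
Product: 27 5,7-bis(benzyloxy)-2-{(2R,3S)-7-(benzyloxy)-3-[(benzyloxy)methyl]-2-[4-(benzyloxy)-3-methoxyphenyl]-2,3-dihydro-1-benzofuran-5-yl}-4H-chromen-4-one, via flavanone 26 (not isolated)
Conditions: I2 (10 mol %), DMSO, 120 °C
Reagents that add atoms: none
Why: Iodine/DMSO oxidative cyclisation of a 2'‑hydroxychalcone: 6‑endo oxa‑Michael closure to the flavanone, α‑iodination and loss of HI give the flavone while DMSO re‑oxidises iodide.

Step 17
Reactants: 27 5,7-bis(benzyloxy)-2-{(2R,3S)-7-(benzyloxy)-3-[(benzyloxy)methyl]-2-[4-(benzyloxy)-3-methoxyphenyl]-2,3-dihydro-1-benzofuran-5-yl}-4H-chromen-4-one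
Product: 29 5,7-bis(benzyloxy)-3-hydroxy-2-{(2R,3S)-7-(benzyloxy)-3-[(benzyloxy)methyl]-2-[4-(benzyloxy)-3-methoxyphenyl]-2,3-dihydro-1-benzofuran-5-yl}-4H-chromen-4-one, via flavone 2,3-epoxide 28 (not isolated)
Conditions: DMDO (acetone solution, 3 equiv), CH2Cl2, 0 °C → rt; then p-TsOH·H2O (cat.), CH2Cl2, rt
Reagents that add atoms: dimethyldioxirane, CC1(C)OO1
Why: Dioxirane epoxidation of the enol‑ether‑like C2=C3 bond of the chromone, followed by acid‑assisted opening and tautomerisation of the epoxide, is the standard flavone‑to‑flavonol oxidation and should proceed at 0 °C before benzylic C–H oxidation sets in.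

Step 18
Reactants: 29 5,7-bis(benzyloxy)-3-hydroxy-2-{(2R,3S)-7-(benzyloxy)-3-[(benzyloxy)methyl]-2-[4-(benzyloxy)-3-methoxyphenyl]-2,3-dihydro-1-benzofuran-5-yl}-4H-chromen-4-one
Product: 30 2,3-dehydrosilychristin
Conditions: H2 (1 atm), 10% Pd/C, THF/MeOH, rt, stopped at full debenzylation
Reagents that add atoms: none
Why: Catalytic hydrogenolysis should remove all five benzyl ethers in one operation, while the chromone double bond and the cyclic benzylic aryl ether of the dihydrofuran are reduced much more slowly.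

Compound list
1 | 2,3-dihydroxybenzaldehyde | O=Cc1cccc(O)c1O | starting material
2 | 3-(benzyloxy)-2-hydroxybenzaldehyde | O=Cc1cccc(OCc2ccccc2)c1O | intermediate
3 | 3-(benzyloxy)-5-bromo-2-hydroxybenzaldehyde | O=Cc1cc(Br)cc(OCc2ccccc2)c1O | intermediate
4 | 2-(allyloxy)-3-(benzyloxy)-5-bromobenzaldehyde | O=Cc1cc(Br)cc(OCc2ccccc2)c1OCC=C | intermediate
5 | N-{2-[2-(allyloxy)-3-(benzyloxy)-5-bromophenyl]-1-tosylethenyl}formamide [not isolated; alkene geometry undefined] | O=CNC(=Cc1cc(Br)cc(OCc2ccccc2)c1OCC=C)S(=O)(=O)c1ccc(C)cc1 | intermediate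
6 | 2-[2-(allyloxy)-3-(benzyloxy)-5-bromophenyl]acetonitrile | N#CCc1cc(Br)cc(OCc2ccccc2)c1OCC=C | intermediate
7 | 2-[2-(allyloxy)-3-(benzyloxy)-5-bromophenyl]acetic acid | OC(=O)Cc1cc(Br)cc(OCc2ccccc2)c1OCC=C | intermediate
8 | (R)-4-benzyl-2-oxazolidinone | O=C1N[C@H](Cc2ccccc2)CO1 | starting material
9 | 2-[2-(allyloxy)-3-(benzyloxy)-5-bromophenyl]acetic pivalic anhydride [not isolated] | CC(C)(C)C(=O)OC(=O)Cc1cc(Br)cc(OCc2ccccc2)c1OCC=C | intermediate
10 | (R)-3-{2-[2-(allyloxy)-3-(benzyloxy)-5-bromophenyl]acetyl}-4-benzyloxazolidin-2-one | O=C(Cc1cc(Br)cc(OCc2ccccc2)c1OCC=C)N1C(=O)OC[C@H]1Cc1ccccc1 | intermediate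
11 | vanillin | COc1cc(C=O)ccc1O | starting material
12 | 4-(allyloxy)-3-methoxybenzaldehyde | COc1cc(C=O)ccc1OCC=C | intermediate
13 | (R)-4-benzyl-3-{(Z)-2-[2-(allyloxy)-3-(benzyloxy)-5-bromophenyl]-1-[(dibutylboranyl)oxy]ethenyl}oxazolidin-2-one [not isolated] | CCCCB(CCCC)O/C(=C\c1cc(Br)cc(OCc2ccccc2)c1OCC=C)N1C(=O)OC[C@H]1Cc1ccccc1 | intermediate
14 | O-dibutylboryl aldolate of 15 [not isolated] | O=C(N1C(=O)OC[C@H]1Cc1ccccc1)[C@H](c1cc(Br)cc(OCc2ccccc2)c1OCC=C)[C@@H](OB(CCCC)CCCC)c1ccc(OCC=C)c(OC)c1 | intermediate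
15 | (R)-3-[(2R,3R)-2-[2-(allyloxy)-3-(benzyloxy)-5-bromophenyl]-3-[4-(allyloxy)-3-methoxyphenyl]-3-hydroxypropanoyl]-4-benzyloxazolidin-2-one | O=C(N1C(=O)OC[C@H]1Cc1ccccc1)[C@H](c1cc(Br)cc(OCc2ccccc2)c1OCC=C)[C@@H](O)c1ccc(OCC=C)c(OC)c1 | intermediate
16 | (1R,2S)-2-[2-(allyloxy)-3-(benzyloxy)-5-bromophenyl]-1-[4-(allyloxy)-3-methoxyphenyl]propane-1,3-diol | OC[C@H](c1cc(Br)cc(OCc2ccccc2)c1OCC=C)[C@@H](O)c1ccc(OCC=C)c(OC)c1 | intermediate
17 | (1R,2S)-2-[3-(benzyloxy)-5-bromo-2-hydroxyphenyl]-1-(4-hydroxy-3-methoxyphenyl)propane-1,3-diol | OC[C@H](c1cc(Br)cc(OCc2ccccc2)c1O)[C@@H](O)c1ccc(O)c(OC)c1 | intermediate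
18 | 4-{(2S)-2-[3-(benzyloxy)-5-bromo-2-hydroxyphenyl]-3-hydroxypropylidene}-2-methoxycyclohexa-2,5-dien-1-one [not isolated] | OC[C@H](c1cc(Br)cc(OCc2ccccc2)c1O)C=C1C=CC(=O)C(OC)=C1 | intermediate
19 | [(2R,3S)-7-(benzyloxy)-5-bromo-2-(4-hydroxy-3-methoxyphenyl)-2,3-dihydro-1-benzofuran-3-yl]methanol | COc1cc([C@@H]2Oc3c(OCc4ccccc4)cc(Br)cc3[C@H]2CO)ccc1O | intermediate
20 | (2R,3S)-7-(benzyloxy)-3-[(benzyloxy)methyl]-2-[4-(benzyloxy)-3-methoxyphenyl]-5-bromo-2,3-dihydro-1-benzofuran | COc1cc([C@@H]2Oc3c(OCc4ccccc4)cc(Br)cc3[C@H]2COCc2ccccc2)ccc1OCc1ccccc1 | intermediate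
21 | {(2R,3S)-7-(benzyloxy)-3-[(benzyloxy)methyl]-2-[4-(benzyloxy)-3-methoxyphenyl]-2,3-dihydro-1-benzofuran-5-yl}lithium [not isolated] | COc1cc([C@@H]2Oc3c(OCc4ccccc4)cc([Li])cc3[C@H]2COCc2ccccc2)ccc1OCc1ccccc1 | intermediate
22 | (2R,3S)-7-(benzyloxy)-3-[(benzyloxy)methyl]-2-[4-(benzyloxy)-3-methoxyphenyl]-2,3-dihydro-1-benzofuran-5-carbaldehyde | COc1cc([C@@H]2Oc3c(OCc4ccccc4)cc(C=O)cc3[C@H]2COCc2ccccc2)ccc1OCc1ccccc1 | intermediate
23 | 2,4,6-trihydroxyacetophenone | CC(=O)c1c(O)cc(O)cc1O | starting material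
24 | 1-[2,4-bis(benzyloxy)-6-hydroxyphenyl]ethan-1-one | CC(=O)c1c(O)cc(OCc2ccccc2)cc1OCc1ccccc1 | intermediate
25 | (E)-1-[2,4-bis(benzyloxy)-6-hydroxyphenyl]-3-{(2R,3S)-7-(benzyloxy)-3-[(benzyloxy)methyl]-2-[4-(benzyloxy)-3-methoxyphenyl]-2,3-dihydro-1-benzofuran-5-yl}prop-2-en-1-one | COc1cc([C@@H]2Oc3c(OCc4ccccc4)cc(/C=C/C(=O)c4c(O)cc(OCc5ccccc5)cc4OCc4ccccc4)cc3[C@H]2COCc2ccccc2)ccc1OCc1ccccc1 | intermediate
26 | 5,7-bis(benzyloxy)-2-{(2R,3S)-7-(benzyloxy)-3-[(benzyloxy)methyl]-2-[4-(benzyloxy)-3-methoxyphenyl]-2,3-dihydro-1-benzofuran-5-yl}chroman-4-one [not isolated; both epimers at the chromanone C2] | COc1cc([C@@H]2Oc3c(OCc4ccccc4)cc(C4Oc5cc(OCc6ccccc6)cc(OCc6ccccc6)c5C(=O)C4)cc3[C@H]2COCc2ccccc2)ccc1OCc1ccccc1 | intermediate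
27 | 5,7-bis(benzyloxy)-2-{(2R,3S)-7-(benzyloxy)-3-[(benzyloxy)methyl]-2-[4-(benzyloxy)-3-methoxyphenyl]-2,3-dihydro-1-benzofuran-5-yl}-4H-chromen-4-one | COc1cc([C@@H]2Oc3c(OCc4ccccc4)cc(-c4oc5cc(OCc6ccccc6)cc(OCc6ccccc6)c5c(=O)c4)cc3[C@H]2COCc2ccccc2)ccc1OCc1ccccc1 | intermediate
28 | 2,3-epoxide of flavone 27 [not isolated; epoxide diastereomers] | COc1cc([C@@H]2Oc3c(OCc4ccccc4)cc(C45Oc6cc(OCc7ccccc7)cc(OCc7ccccc7)c6C(=O)C4O5)cc3[C@H]2COCc2ccccc2)ccc1OCc1ccccc1 | intermediate
29 | 5,7-bis(benzyloxy)-3-hydroxy-2-{(2R,3S)-7-(benzyloxy)-3-[(benzyloxy)methyl]-2-[4-(benzyloxy)-3-methoxyphenyl]-2,3-dihydro-1-benzofuran-5-yl}-4H-chromen-4-one | COc1cc([C@@H]2Oc3c(OCc4ccccc4)cc(-c4oc5cc(OCc6ccccc6)cc(OCc6ccccc6)c5c(=O)c4O)cc3[C@H]2COCc2ccccc2)ccc1OCc1ccccc1 | intermediate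
30 | 2,3-dehydrosilychristin, 3,5,7-trihydroxy-2-[(2R,3S)-7-hydroxy-2-(4-hydroxy-3-methoxyphenyl)-3-(hydroxymethyl)-2,3-dihydro-1-benzofuran-5-yl]-4H-chromen-4-one | COc1cc([C@@H]2Oc3c(O)cc(-c4oc5cc(O)cc(O)c5c(=O)c4O)cc3[C@H]2CO)ccc1O | target

Total step count: 18.
Longest linear sequence: 16 steps (steps 1–6, 8–13 and 15–18, from 2,3-dihydroxybenzaldehyde); steps 7 and 14 are one-step side branches.

Steps most likely to fail

Step 8. The addition of the hindered, ortho‑disubstituted arylacetyl enolate to an electron‑rich aldehyde may be slow and reversible, and retro‑aldol cleavage or epimerisation of the doubly benzylic α‑carbon may erode the stereochemistry, either in the aldol or during removal of the auxiliary. The fallback sets out from acid 7 and returns at diol 16. Acid 7 is coupled with commercial (R)-4-benzyl-1,3-thiazolidine-2-thione (EDC·HCl, DMAP, CH2Cl2) to give the N‑acyl thiazolidinethione 2-[2-(allyloxy)-3-(benzyloxy)-5-bromophenyl]-1-[(4R)-4-benzyl-2-thioxo-1,3-thiazolidin-3-yl]ethan-1-one F1. Enolisation with TiCl4 (1.05 equiv), iPr2NEt (1.1 equiv) and N‑methylpyrrolidinone (1 equiv) in CH2Cl2 at 0 °C, then addition of aldehyde 12 at −78 °C (Crimmins conditions for the Evans‑type syn adduct), should give the (2R,3R) aldol thioimide F2 with the same α‑configuration as 15. The thioimide is far easier to cleave than the oxazolidinone, so NaBH4 in THF/EtOH at 0 °C should deliver 16 before retro‑aldol can compete.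

Step 11. Under Brønsted acid the ionised benzylic centre may lose formaldehyde by retro‑Prins fragmentation, tautomerise to the stilbene (which would destroy C3), or be captured intermolecularly by a second electron‑rich ring. The fallback sets out from 17 and returns at 19, separating quinone methide formation from the acid. Me3SiBr in CH2Cl2 at 0 °C converts the 4‑hydroxybenzylic carbinol into the benzylic bromide 4-[(2S)-1-bromo-2-[3-(benzyloxy)-5-bromo-2-hydroxyphenyl]-3-hydroxypropyl]-2-methoxyphenol F3. Brief shaking with cold aqueous NaHCO3 eliminates HBr and generates quinone methide 18 under essentially neutral conditions (the standard preparation of lignin‑type quinone methides). In dilute CH2Cl2, 18 should close to 19 by the same 5‑exo‑trig phenol addition, if necessary with a trace of acetic acid to equilibrate to trans.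

Step 17. Epoxidation of the electron‑poor chromone double bond is slow, so oxidation of the benzylic ether C–H bonds (including C2–H of the dihydrofuran) or of the polyalkoxy arenes by excess dioxirane may overtake it. The fallback sets out from flavone 27 and returns at 29 without an electrophilic oxidant acting on the whole molecule. C3 of the chromone is deprotonated with LDA in THF at −78 °C to the 3‑lithioflavone F4. This is trapped with trimethyl borate to give the dimethyl (4‑oxo‑4H‑chromen‑3‑yl)boronate F5, and oxidation of the C–B bond with H2O2/AcOH at 0 °C should give flavonol 29 (directed lithiation–borylation–oxidation of flavones).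

Further compounds
F1 | step 8 | 2-[2-(allyloxy)-3-(benzyloxy)-5-bromophenyl]-1-[(4R)-4-benzyl-2-thioxo-1,3-thiazolidin-3-yl]ethan-1-one | O=C(Cc1cc(Br)cc(OCc2ccccc2)c1OCC=C)N1C(=S)SC[C@H]1Cc1ccccc1
F2 | step 8 | (2R,3R)-2-[2-(allyloxy)-3-(benzyloxy)-5-bromophenyl]-3-[4-(allyloxy)-3-methoxyphenyl]-1-[(4R)-4-benzyl-2-thioxo-1,3-thiazolidin-3-yl]-3-hydroxypropan-1-one | O=C(N1C(=S)SC[C@H]1Cc1ccccc1)[C@H](c1cc(Br)cc(OCc2ccccc2)c1OCC=C)[C@@H](O)c1ccc(OCC=C)c(OC)c1
F3 | step 11 | 4-[(2S)-1-bromo-2-[3-(benzyloxy)-5-bromo-2-hydroxyphenyl]-3-hydroxypropyl]-2-methoxyphenol (both C1 epimers) | OC[C@H](c1cc(Br)cc(OCc2ccccc2)c1O)C(Br)c1ccc(O)c(OC)c1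
F4 | step 17 | {5,7-bis(benzyloxy)-2-[(2R,3S)-7-(benzyloxy)-3-[(benzyloxy)methyl]-2-[4-(benzyloxy)-3-methoxyphenyl]-2,3-dihydro-1-benzofuran-5-yl]-4-oxo-4H-chromen-3-yl}lithium | COc1cc([C@@H]2Oc3c(OCc4ccccc4)cc(-c4oc5cc(OCc6ccccc6)cc(OCc6ccccc6)c5c(=O)c4[Li])cc3[C@H]2COCc2ccccc2)ccc1OCc1ccccc1
F5 | step 17 | dimethyl {5,7-bis(benzyloxy)-2-[(2R,3S)-7-(benzyloxy)-3-[(benzyloxy)methyl]-2-[4-(benzyloxy)-3-methoxyphenyl]-2,3-dihydro-1-benzofuran-5-yl]-4-oxo-4H-chromen-3-yl}boronate | COc1cc([C@@H]2Oc3c(OCc4ccccc4)cc(-c4oc5cc(OCc6ccccc6)cc(OCc6ccccc6)c5c(=O)c4B(OC)OC)cc3[C@H]2COCc2ccccc2)ccc1OCc1ccccc1
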